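The route rests on reading the butenolide (ring atoms O1, C2, C3, C4, C5) and its exocyclic benzylidene carbon C6 as the cycloisomer of a (Z)-3,5-diarylpent-2-en-4-ynoic acid, so that C5 and C6 enter together as an alkyne. Propiolic acid 1 is hydroiodinated to the (Z)-β-iodoacrylic acid 2, the precursor, which carries its carboxyl group cis to iodine. In one operation, coupling of 2 with 4-ethynylanisole 3 forms C4–C5 and the cis carboxylate of the transient enynoic acid 4 closes O1–C5, giving the Z-benzylidene butenolide 5 with both aryl rings in place. Ether cleavage and fourfold ortho-bromination then deliver rubrolide A.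

Key step: step 2

Assumption: both starting materials are bought; atom labels (O1, carbonyl C2, C3, C4, C5, exocyclic C6) follow the furanone numbering of the target.

Step 1
Reactants: 1 3-(4-methoxyphenyl)propiolic acid
Product: 2 (Z)-3-iodo-3-(4-methoxyphenyl)acrylic acid
Conditions: NaI (3 equiv), AcOH, 110 °C
Reagents that add atoms: sodium iodide, [Na+].[I-]
Why: Hydroiodination of an alk-2-ynoic acid with HI generated from NaI and AcOH: iodide adds to C3 (the position favoured both by conjugate addition and by the anisyl group) and C2 is protonated anti, so H and I end up trans and the carboxyl group cis to iodine, which is the Z acid; no stereocentre is formed.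

Step 2
Reactants: 2 (Z)-3-iodo-3-(4-methoxyphenyl)acrylic acid; 3 4-ethynylanisole (1.3 equiv)
Product: 5 (Z)-5-(4-methoxybenzylidene)-4-(4-methoxyphenyl)furan-2(5H)-one, via enynoic acid 4 (not isolated)
Conditions: Pd(PPh3)4 (5 mol %), CuI (10 mol %), Et3N (3 equiv), degassed MeCN, rt
Reagents that add atoms: none
Why: Zerovalent palladium inserts into the vinyl C–I bond of 2 with retention of geometry, the copper acetylide generated from 3, CuI and Et3N transfers the alkynyl group, and reductive elimination forms C4–C5, giving the triethylammonium salt of enynoic acid 4 with the carboxylate cis to the alkyne. The alkyne of 4, π-activated by a soft metal centre in the mixture (divalent palladium or monovalent copper), is attacked at C5 by the carboxylate oxygen from the face opposite the metal, and protonolysis of the resulting C6–metal bond by triethylammonium releases 5 and the catalyst. The closest known reaction type is the tandem Sonogashira coupling and lactonization of (Z)-3-iodoalk-2-enoic acids with terminal alkynes to (Z)-5-ylidenebutenolides. The butenolide ring closes in the 5-exo-dig mode by O1–C5 bond formation. No stereocentre is created, and the Z geometry at C5=C6 follows from anti oxymetalation and stereoretentive protodemetalation, which leave the anisyl group cis to O1. The step needs 5-exo rather than 6-endo closure (which would give the isomeric 4,6-diaryl-2-pyranone) and coupling only at the vinyl iodide; the rigid cis-acrylate tether that holds the carboxylate oxygen next to C5, the mild basic medium at room temperature and the absence of any aryl halide in 2 and 3 secure this, whereas the electron-rich anisyl group on C6 is the feature that works against it.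

Step 3
Reactants: 5 (Z)-5-(4-methoxybenzylidene)-4-(4-methoxyphenyl)furan-2(5H)-one
Product: 7 (Z)-5-(4-hydroxybenzylidene)-4-(4-hydroxyphenyl)furan-2(5H)-one (rubrolide E), via bis(aryloxydibromoborane) 6 (not isolated)
Conditions: BBr3 (6 equiv), CH2Cl2, −78 °C to rt; then H2O, 0 °C
Reagents that add atoms: none
Why: Aryl methyl ether cleavage with BBr3: boron binds each ether oxygen, bromide attacks the methyl group in an SN2 step to release bromomethane and leave the aryloxyborane 6, and water then hydrolyses the B–O bonds; the sp2 C–O bonds of the enol lactone are not cleaved under these conditions and the Z alkene is not touched.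

Step 4
Reactants: 7 (Z)-5-(4-hydroxybenzylidene)-4-(4-hydroxyphenyl)furan-2(5H)-one
Product: 8 (Z)-5-(3,5-dibromo-4-hydroxybenzylidene)-4-(3,5-dibromo-4-hydroxyphenyl)furan-2(5H)-one (rubrolide A)
Conditions: Br2 (4.1 equiv, added slowly as a solution in AcOH), AcOH, rt, dark
Reagents that add atoms: bromine, BrBr
Why: Electrophilic aromatic bromination of two para-substituted phenols: each hydroxyl group activates only its two ortho positions because the para position carries the butenolide framework, so four equivalents of bromine added slowly should fill exactly the four required positions, while the C3=C4 and C5=C6 alkenes, conjugated to the lactone carbonyl and attached to the acylated oxygen O1, react far more slowly than a phenol.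

Compound list
1 | 3-(4-methoxyphenyl)propiolic acid | COc1ccc(C#CC(=O)O)cc1 | starting material
2 | (Z)-3-iodo-3-(4-methoxyphenyl)acrylic acid (carboxyl cis to iodine) | OC(=O)/C=C(\I)c1ccc(OC)cc1 | intermediate
3 | 4-ethynylanisole | C#Cc1ccc(OC)cc1 | starting material
4 | (Z)-3,5-bis(4-methoxyphenyl)pent-2-en-4-ynoic acid (carboxyl cis to the alkyne; present as its triethylammonium salt, not isolated) | OC(=O)/C=C(\C#Cc1ccc(OC)cc1)c1ccc(OC)cc1 | intermediate
5 | (Z)-5-(4-methoxybenzylidene)-4-(4-methoxyphenyl)furan-2(5H)-one (benzylidene aryl cis to O1) | O=C1C=C(c2ccc(OC)cc2)/C(=C/c2ccc(OC)cc2)O1 | intermediate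
6 | (Z)-5-[4-(dibromoboryloxy)benzylidene]-4-[4-(dibromoboryloxy)phenyl]furan-2(5H)-one (not isolated) | O=C1C=C(c2ccc(OB(Br)Br)cc2)/C(=C/c2ccc(OB(Br)Br)cc2)O1 | intermediate
7 | (Z)-5-(4-hydroxybenzylidene)-4-(4-hydroxyphenyl)furan-2(5H)-one (rubrolide E) | O=C1C=C(c2ccc(O)cc2)/C(=C/c2ccc(O)cc2)O1 | intermediate
8 | (Z)-5-(3,5-dibromo-4-hydroxybenzylidene)-4-(3,5-dibromo-4-hydroxyphenyl)furan-2(5H)-one (rubrolide A) | O=C1C=C(c2cc(Br)c(O)c(Br)c2)/C(=C/c2cc(Br)c(O)c(Br)c2)O1 | target

Total step count: 4. Longest linear sequence: 4 steps (1 to 2 to 5 to 7 to 8); 3 enters at step 2.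

Steps most likely to fail

Step 2 (key step). The carboxylate may add to the far alkyne carbon C6 (6-endo-dig closure), a path that the electron-donating anisyl group on C6 encourages, and the terminal alkyne may be consumed by copper-mediated oxidative homocoupling. The fallback separates bond formation from ring closure; it sets out from 2 and 3 and comes back to the route at 5. Acid 2 is methylated with (trimethylsilyl)diazomethane in toluene–MeOH at 0 °C to give methyl (Z)-3-iodo-3-(4-methoxyphenyl)acrylate F1. Sonogashira coupling of this ester with 3 (PdCl2(PPh3)2, CuI, Et3N, THF, rt) should give methyl (Z)-3,5-bis(4-methoxyphenyl)pent-2-en-4-ynoate F2, which cannot lactonize. Saponification (LiOH, THF–H2O, then dilute HCl) gives acid 4, now isolated. Ring closure with catalytic AgNO3 in acetone at rt, a silver-mediated cycloisomerization known to give the five-membered ylidene lactone from (Z)-2-en-4-ynoic acids, then leads to 5, and its solvent and temperature can be tuned for the exo mode independently of the coupling.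

Step 1. In hot acetic acid the arylpropiolic acid may lose CO2 or be hydrated at the anisyl-activated alkyne, and the double-bond geometry may erode if iodide adds through a free vinyl cation. The fallback masks the carboxyl group during the hydroiodination; it sets out from 1 and comes back at 2. Alkylation of 1 (EtI, K2CO3, DMF, rt) gives ethyl 3-(4-methoxyphenyl)propiolate F3. Hydroiodination of the ester (NaI, AcOH, 70 °C), which cannot decarboxylate and reacts by conjugate addition at the lower temperature, should give ethyl (Z)-3-iodo-3-(4-methoxyphenyl)acrylate F4. Mild saponification (LiOH, THF–H2O, 0 °C, then dilute HCl) returns 2.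

Step 3. Long exposure of the ylidenebutenolide to BBr3 and HBr may isomerize the C5=C6 alkene or open the enol lactone on quenching, and cleavage may stop after one ether. The fallback frees the phenol before the ring exists; it sets out from 2 and comes back at 7. Treatment of 2 with BBr3 (CH2Cl2, −78 °C to rt) gives dibromoboryl (Z)-3-[4-(dibromoboryloxy)phenyl]-3-iodoacrylate F5 (not isolated), which water hydrolyses to (Z)-3-(4-hydroxyphenyl)-3-iodoacrylic acid F6. This acid is then coupled with purchased 4-ethynylphenol (C#Cc1ccc(O)cc1) under the catalyst system of step 2, which tolerates free phenols. The coupling should pass through (Z)-3,5-bis(4-hydroxyphenyl)pent-2-en-4-ynoic acid F7 (not isolated) and give 7 directly, so that the finished butenolide never meets the Lewis acid.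

Further compounds
F1 | step 2 | methyl (Z)-3-iodo-3-(4-methoxyphenyl)acrylate | COC(=O)/C=C(\I)c1ccc(OC)cc1
F2 | step 2 | methyl (Z)-3,5-bis(4-methoxyphenyl)pent-2-en-4-ynoate | COC(=O)/C=C(\C#Cc1ccc(OC)cc1)c1ccc(OC)cc1
F3 | step 1 | ethyl 3-(4-methoxyphenyl)propiolate | CCOC(=O)C#Cc1ccc(OC)cc1
F4 | step 1 | ethyl (Z)-3-iodo-3-(4-methoxyphenyl)acrylate | CCOC(=O)/C=C(\I)c1ccc(OC)cc1
F5 | step 3 | dibromoboryl (Z)-3-[4-(dibromoboryloxy)phenyl]-3-iodoacrylate (not isolated) | O=C(OB(Br)Br)/C=C(\I)c1ccc(OB(Br)Br)cc1
F6 | step 3 | (Z)-3-(4-hydroxyphenyl)-3-iodoacrylic acid | OC(=O)/C=C(\I)c1ccc(O)cc1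
F7 | step 3 | (Z)-3,5-bis(4-hydroxyphenyl)pent-2-en-4-ynoic acid (not isolated) | OC(=O)/C=C(\C#Cc1ccc(O)cc1)c1ccc(O)cc1
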